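I decided to count target in mM instead of percent of the charge, and the two earlier runs then read as one.

the same everywhere: gas phase 42 mM (held)

|  | solid substrate | remark | time |
|---|---|---|---|
| larch | 0.15 M | run made earlier |  |
| maple | 0.60 M | run made earlier |  |
| flask | 0.30 M |  | 40 h |

- larch (time / h: target / %, solid substrate / %): 4.00: 2.1, 93.6; 12.0: 11.8, 79.6; 20.0: 19.2, 66.6; 30.0: 32.0, 50.0
- maple (time / h: target / %, solid substrate / %): 8.00: 3.4, 97.8; 15.0: 2.9, 94.0; 25.0: 6.9, 88.8; 30.0: 7.7, 88.8

(each reading ± 1 percentage point)

- solid, in amounts per volume of the solution: solid substrate
- at the start none of the gas is dissolved
- candidate steps: gas phase <-> dissolved gas; starting material + dissolved gas -> target; starting material -> side product; solid substrate <-> starting material; target <-> isomer of the product; dissolved gas -> decomposed reagent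
- at the start none of the solid substrate is in solution

The percentages look unlike, but at 30.0 h the larch run held 48.0 mM of target and the maple run, charged with 0.60 M against 0.15 M, held 46.2 mM. So target did not follow the charge: these readings look zero order in the solid. Between its second and last readings the larch run gained 1.68 mM h⁻¹, and this I carried as the steady target rate, target gained per hour in a litre of solution.

At the larch pace of solid loss the flask would lose 100 mM of its 0.30 M by 40 h, so solid should remain and I froze the rate. Running the larch amount forward gave me 64.8 mM, which is 21.6% of the flask's charge.

* how much target there is at 40 h, in percent of the solid substrate charged
* the change that raises the amount of target at 40 h, in percent of the solid substrate charged most ("none" if none brings more than 2 percentage points) (violet / blue / teal / green / none)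
* amount of target at 40 h, in percent of the solid substrate charged, after teal

- violet: doubling the dissolution coefficient of the solid substrate, all else as stated
- blue: doubling the saturation concentration of gas phase, all else as stated
- teal: doubling the solubility of the solid substrate, all else as stated
- green: doubling the transfer coefficient of the gas phase, all else as stated

The forecast said 21%, with teal as the best change, giving 37%, on the ground that “supply is probably limited by solubility”. My own line gave 21.6% for the flask and nothing on the changes.

The flask gave 22.6%. The best change was teal, which brought 19 percentage points, more than any other, and reached 41.3%; violet brought 11 points, blue 7.1 points and green 1.4 points.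

    gas phase ⇌ dissolved gas, rate k1*(csat - [dissolved gas]) (kL = 0.250 h⁻¹)
    starting material + dissolved gas → target (k = 4.10 L mol⁻¹ h⁻¹)
    starting material → side product (k = 0.0220 h⁻¹)
    solid substrate ⇌ starting material, rate k4*(cs4 - [starting material]) while solid is left; crystals form when [starting material] > cs4 (solubility = 0.0540 M, k = 0.0590 h⁻¹)
    target ⇌ isomer of the product (K = 3.00, k = 0.00180 h⁻¹)
    dissolved gas → decomposed reagent (k = 0.00530 h⁻¹)

The flask held 67.8 mM of target against my 64.8 mM, with 67.9% of its solid substrate still undissolved. Target stood there because of the low solubility of the starting material together with the time allowed: without that solubility limit the flask reached 63.9%, and left ten times as long it reached 50.8%. A neighbouring flask charged with 0.12 M, still holding 19.8% as solid at 40 h, should by the same rate have reached 54.0%; it gave 56.5%.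

The readings were generated by integration with made-up constants; scatter was added.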